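Retrosynthetic cuts, in order: the purine bonds C8–N7 and C8–N9 (giving an ortho-hydroxy aldehyde on ring A plus 2,5,6-triaminopyrimidin-4(3H)-one), the ring A–CHO bond, the piperazine bonds N4–C3 and N1–C6 (giving a bis(α-amino aldehyde)), the C2–H and C5–H bonds (giving two enamides), the two Cα=Cβ bonds, and last the ring A–O–ring B ether bond.
Enabling feature: the only stereocentres are piperazine C2 (carrying the CH2 of para-phenylene ring B) and C5 (carrying the CH2 of phenol ring A). Both are S and each sits in an N–CH(CH2Ar)–C unit, the α-carbon of an arylalanine, so both map onto the prochiral alkene carbons of one achiral diaryl ether bis(dehydroamino ester).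
Forward order: ether bond (SNAr), two alkenes (double olefination), two stereocentres (double hydrogenation). The 14-membered macrocycle and the piperazine ring then close together from the bis(amino aldehyde), and the imidazole ring of the guanine is annulated last onto a formyl group placed ortho to the ring A phenol.
Stereochemistry: both centres come from the chiral bisphospholane ligand on rhodium in one operation. All later bonds form at nitrogen, at the former carboxyl carbons or on ring A, so C2 and C5 only have to be preserved.

Key step: step 3

Remark: the N7-H and N9-H forms of the purine are tautomers of one compound, so the target is written as the N7-H form of its SMILES. The piperazine is numbered N1, C2 (CH2 to ring B), C3, N4, C5 (CH2 to ring A), C6.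

Step 1
Reactants: 1 4-benzyloxy-3-hydroxybenzaldehyde; 2 4-fluorobenzaldehyde
Product: 3 4-benzyloxy-3-(4-formylphenoxy)benzaldehyde
Conditions: K2CO3, DMF, 110 °C
Reagents that add atoms: none
Why: Nucleophilic aromatic substitution (SNAr), in which the para-formyl group stabilises the Meisenheimer adduct so that the potassium phenoxide of 1 displaces fluoride, and both non-enolisable aldehydes tolerate the carbonate base.

Step 2
Reactants: 3 4-benzyloxy-3-(4-formylphenoxy)benzaldehyde; 4 N-Cbz-2-(dimethoxyphosphoryl)glycine methyl ester (2.4 equiv)
Product: 5 dimethyl (Z,Z)-bis(N-Cbz-dehydroamino ester) of the ring A–O–ring B diaryl ether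
Conditions: DBU, CH2Cl2, 0 °C → rt
Reagents that add atoms: none
Why: Double Horner–Wadsworth–Emmons olefination under the amidine-base conditions usual for phosphonoglycinates, which favour the (Z)-enamide at each aryl aldehyde and leave the benzyl ether untouched.

Step 3
Reactants: 5 dimethyl (Z,Z)-bis(N-Cbz-dehydroamino ester) of the diaryl ether
Product: 6 (S,S)-bis(N-Cbz amino ester) of the diaryl ether (O-benzyl-N,N'-di-Cbz-L,L-isodityrosine dimethyl ester)
Conditions: [Rh(cod)((S,S)-Et-DuPhos)]OTf (2 mol %), H2 (5 bar), degassed MeOH–CH2Cl2, rt
Reagents that add atoms: none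
Why: The cationic monovalent rhodium precatalyst sheds cod under H2, each enamide then binds as a chelate through its C=C bond and its carbamate carbonyl oxygen, and oxidative addition of H2, migratory insertion and reductive elimination place both hydrogens on one alkene face, forming the future C2–H and C5–H bonds. The closest known reaction type is the rhodium–bisphospholane asymmetric hydrogenation of (Z)-α-(acylamino)cinnamates, which has also been run at both ends of bis(dehydroamino esters). No ring closes in this step. The future C2 (ring B arm) and C5 (ring A arm) are each set as S by the C2-symmetric (S,S)-ligand alone, because the diaryl ether keeps the two sites too far apart to influence each other. The step needs enantioface selectivity at both alkenes, secured by the chelating NH-Cbz group and the uniform Z geometry (this ligand class reduces stray E isomer in the same sense), and chemoselectivity over benzyl ether, Cbz groups and arenes, secured by a homogeneous catalyst that does not cleave benzylic C–O bonds. Since two independent events are combined, the mirror-image (R,R) product should be statistically suppressed and any error should appear as (R,S) or (S,R) diastereomers that can be separated.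

Step 4
Reactants: 6 (S,S)-bis(N-Cbz amino ester)
Product: 7 (S,S)-bis(N-Cbz α-amino aldehyde) of the diaryl ether
Conditions: iBu2AlH (DIBAL-H, 6 equiv), toluene–CH2Cl2, −78 °C; MeOH quench at −78 °C, then aqueous potassium sodium tartrate; used crude
Reagents that add atoms: none
Why: Partial reduction of N-carbamoyl α-amino methyl esters with iBu2AlH is a standard entry to N-protected α-amino aldehydes, since at −78 °C the hydride adduct of each ester does not collapse before the cold quench, and omitting chromatography protects the two S centres from epimerisation.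

Step 5
Reactants: 7 (S,S)-bis(N-Cbz α-amino aldehyde)
Product: 10 (2S,5S)-macrocyclic piperazine phenol, via free bis(amino aldehyde) 8 (not isolated), via bridged 2,5-dihydropyrazine 9 (not isolated)
Conditions: H2 (1 atm), Pd(OH)2/C, MeOH–AcOH 20:1, slow syringe-pump addition of 7 (final 1 mM), rt; then H2 (4 bar), rt
Reagents that add atoms: none
Why: Proposed new method: hydrogenolysis removes both Cbz groups and the benzyl ether, each freed amine can only condense with the aldehyde of the other arm (N4 with C3, N1 with C6, closure within one arm being a three-membered ring), the first condensation closes the 14-membered ring and the second is a fast six-membered closure to 9, whose two CH=N bonds are then hydrogenated without touching C2–H or C5–H, while the low stationary concentration disfavours oligomers and the strain of a bridged planar pyrazine disfavours aromatisation; the closest known reaction type is the head-to-tail self-condensation of α-amino aldehydes released from their Cbz derivatives by hydrogenolysis, combined with reductive amination, so far an intermolecular process not yet run across a tether to a bridged piperazine.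

Step 6
Reactants: 10 (2S,5S)-macrocyclic piperazine phenol
Product: 11 N1,N4-di-Boc macrocyclic piperazine phenol
Conditions: Boc2O (2.2 equiv), Et3N, CH2Cl2–MeOH, 0 °C → rt
Reagents that add atoms: di-tert-butyl dicarbonate, CC(C)(C)OC(=O)OC(=O)OC(C)(C)C
Why: Carbamate formation (N-Boc protection), in which the two secondary amines are far more nucleophilic than the phenol, so without an acylation catalyst only nitrogen reacts and the amines are masked against formaldehyde in the next step.

Step 7
Reactants: 11 N1,N4-di-Boc macrocyclic piperazine phenol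
Product: 13 ring A ortho-hydroxy aldehyde of the di-Boc macrocycle, via hydroxymethyl phenol 12 (not isolated)
Conditions: MgCl2, Et3N, (CH2O)n, MeCN, reflux; aqueous NH4Cl
Reagents that add atoms: paraformaldehyde (reacts as formaldehyde), C=O
Why: Magnesium-mediated ortho-formylation of a phenol (Casnati–Skattebøl reaction), in which the magnesium phenoxide delivers formaldehyde to the only free ortho carbon (the other ortho position carries the aryloxy group, the para position the CH2 bridge) to give 12, which passes a hydride to a second formaldehyde under conditions that Boc-protected tyrosine derivatives tolerate.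

Step 8
Reactants: 13 ring A ortho-hydroxy aldehyde; 14 2,5,6-triaminopyrimidin-4(3H)-one sulfate
Product: 16 N1,N4-di-Boc-guanipiperazine A, via Schiff base 15 (not isolated)
Conditions: NaOAc, DMSO–MeOH, 50 °C; then I2 (1.1 equiv), 50 °C; aqueous Na2S2O3
Reagents that add atoms: none
Why: Traube-type purine synthesis in its oxidative aldehyde variant, in which the most nucleophilic 5-amino group forms the hydrogen-bonded Schiff base 15, the neighbouring 6-amino group adds to the imine carbon and iodine removes two hydrogens to aromatise the imidazole ring, as known for 8-arylxanthines and 2-arylbenzimidazoles, while the phenol offers no free ortho or para position for iodination.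

Step 9
Reactants: 16 N1,N4-di-Boc-guanipiperazine A
Product: 17 guanipiperazine A
Conditions: TFA–CH2Cl2 1:3, 0 °C → rt; then aqueous NH3, reversed-phase purification
Reagents that add atoms: none
Why: Acidolysis of the two tert-butyl carbamates with loss of isobutene and CO2, which touches neither the diaryl ether, the purine nor the two stereocentres.

Compound list
1 | 4-benzyloxy-3-hydroxybenzaldehyde | O=Cc1ccc(OCc2ccccc2)c(O)c1 | starting material
2 | 4-fluorobenzaldehyde | O=Cc1ccc(F)cc1 | starting material
3 | 4-benzyloxy-3-(4-formylphenoxy)benzaldehyde | O=Cc1ccc(Oc2cc(C=O)ccc2OCc2ccccc2)cc1 | intermediate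
4 | N-Cbz-2-(dimethoxyphosphoryl)glycine methyl ester | COC(=O)C(NC(=O)OCc1ccccc1)P(=O)(OC)OC | starting material
5 | dimethyl (Z,Z)-bis(N-Cbz-dehydroamino ester) of the ring A–O–ring B diaryl ether, ring A phenol as benzyl ether | COC(=O)/C(=C/c1ccc(Oc2cc(/C=C(\NC(=O)OCc3ccccc3)C(=O)OC)ccc2OCc2ccccc2)cc1)NC(=O)OCc1ccccc1 | intermediate
6 | (S,S)-bis(N-Cbz amino ester), O-benzyl-N,N'-di-Cbz-L,L-isodityrosine dimethyl ester | COC(=O)[C@H](Cc1ccc(Oc2cc(C[C@@H](C(=O)OC)NC(=O)OCc3ccccc3)ccc2OCc2ccccc2)cc1)NC(=O)OCc1ccccc1 | intermediate
7 | (S,S)-bis(N-Cbz α-amino aldehyde) of the diaryl ether | O=C[C@H](Cc1ccc(Oc2cc(C[C@@H](C=O)NC(=O)OCc3ccccc3)ccc2OCc2ccccc2)cc1)NC(=O)OCc1ccccc1 | intermediate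
8 | free (S,S)-bis(α-amino aldehyde) with free ring A phenol (not isolated) | O=C[C@H](Cc1ccc(Oc2cc(C[C@@H](C=O)N)ccc2O)cc1)N | intermediate
9 | (2S,5S)-2,5-dihydropyrazine bridged by CH2–ring B–O–ring A–CH2 (not isolated) | Oc1ccc2cc1Oc1ccc(cc1)C[C@H]1C=N[C@H](C=N1)C2 | intermediate
10 | (2S,5S)-cis-piperazine bridged by CH2–ring B–O–ring A–CH2, 14-membered cyclophane with free phenol | Oc1ccc2cc1Oc1ccc(cc1)C[C@H]1CN[C@H](CN1)C2 | intermediate
11 | N1,N4-di-Boc derivative of 10 | Oc1ccc2cc1Oc1ccc(cc1)C[C@H]1CN(C(=O)OC(C)(C)C)[C@H](CN1C(=O)OC(C)(C)C)C2 | intermediate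
12 | ortho-hydroxymethyl phenol derived from 11, present as its magnesium phenoxide (not isolated) | OCc1cc2cc(c1O)Oc1ccc(cc1)C[C@H]1CN(C(=O)OC(C)(C)C)[C@H](CN1C(=O)OC(C)(C)C)C2 | intermediate
13 | ortho-hydroxy aldehyde, CHO on ring A next to the phenol and opposite the aryloxy group | O=Cc1cc2cc(c1O)Oc1ccc(cc1)C[C@H]1CN(C(=O)OC(C)(C)C)[C@H](CN1C(=O)OC(C)(C)C)C2 | intermediate
14 | 2,5,6-triaminopyrimidin-4(3H)-one sulfate | Nc1nc(N)c(N)c(=O)[nH]1.OS(=O)(=O)O | starting material
15 | (E)-Schiff base of 13 with the 5-amino group of the pyrimidinone (not isolated) | Nc1nc(N)c(/N=C/c2cc3cc(c2O)Oc2ccc(cc2)C[C@H]2CN(C(=O)OC(C)(C)C)[C@H](CN2C(=O)OC(C)(C)C)C3)c(=O)[nH]1 | intermediate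
16 | N1,N4-di-Boc-guanipiperazine A | Nc1nc2nc(-c3cc4cc(c3O)Oc3ccc(cc3)C[C@H]3CN(C(=O)OC(C)(C)C)[C@H](CN3C(=O)OC(C)(C)C)C4)[nH]c2c(=O)[nH]1 | intermediate
17 | guanipiperazine A, (2S,5S) | Nc1nc2nc(-c3cc4cc(c3O)Oc3ccc(cc3)C[C@H]3CN[C@H](CN3)C4)[nH]c2c(=O)[nH]1 | target

Total step count: 9. Longest linear sequence: 9 steps (1 → 17).

Steps most likely to fail

Step 5 (the labelled step). Intermolecular imine formation may outrun closure of the strained 14-membered ring and lead to oligomerisation. Imine–enamine tautomerisation at the dihydropyrazine stage may erode the configuration at C2 and C5. Dehydrogenation on the palladium surface may drain material towards the aromatic oxidation level.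

The fallback keeps the double hydrogenation but makes the two arms orthogonal, so that the two C–N bonds are closed one after the other by known reactions. It sets out from 1 and comes back at 10.
- Compound 1 is olefinated (DBU, 2.2 equiv, CH2Cl2) with commercial N-Boc-2-(dimethoxyphosphoryl)glycine methyl ester to the phenolic (Z)-N-Boc-dehydroamino ester F1.
- SNAr on 2 (K2CO3, DMF) gives the diaryl ether mono-aldehyde F2, and olefination with 4 gives the mixed N-Boc/N-Cbz (Z,Z)-bis(dehydroamino ester) F3.
- Hydrogenation exactly as in step 3 should give the mixed (S,S)-bis(amino ester) F4, and iBu2AlH at −78 °C the mixed bis(aldehyde) F5.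
- TFA removes only the Boc group and gives the ring A arm amino aldehyde F6, kept as its trifluoroacetate.
- F6 is added slowly to NaBH(OAc)3 in dilute 1,2-dichloroethane, so that the N4–C3 bond alone is closed by an irreversible macrocyclic reductive amination to the 14-membered secondary amine F7.
- Hydrogenolysis (H2, Pd/C, MeOH) then frees N1 and the phenol. N1 condenses with the remaining aldehyde to the six-membered cyclic imine F8, which is reduced in the same flask to 10.

Step 8. Poor solubility of the pyrimidine partner, an unfavourable position of the imine/ring-closed equilibrium, and over-oxidation of the electron-rich aminopyrimidine by iodine may stall the annulation.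

The fallback replaces oxidative ring closure by the acylation and cyclodehydration variant of the Traube synthesis. It sets out from 13 and comes back at 16.
- Pinnick oxidation (NaClO2, NaH2PO4, 2-methyl-2-butene, tBuOH–H2O) should give the salicylic acid F9.
- Carbodiimide coupling (EDC·HCl, HOBt, DMF) with 14, released with NaOAc, acylates the 5-amino group selectively to the 5-carboxamide F10.
- Heating with aqueous NaOH in EtOH closes the imidazole ring by loss of water to 16. The Boc groups are stable to base.

Step 4. Over-reduction of one or both esters, incomplete conversion to ester–aldehyde mixtures, and epimerisation of the α-amino aldehydes during work-up may lower both throughput and stereochemical purity.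

The fallback passes through the alcohol oxidation level. It sets out from 6 and comes back at 7.
- LiBH4 (THF–MeOH, 0 °C → rt) reduces both esters fully to the stable, purifiable bis(N-Cbz amino alcohol) F11.
- Parikh–Doering oxidation (SO3·pyridine, DMSO, Et3N, 0 °C), a method known to give N-protected α-amino aldehydes with retention of configuration, returns 7.

Further compounds
F1 | step 5 | methyl (Z)-2-(Boc-amino)-3-(4-benzyloxy-3-hydroxyphenyl)acrylate | COC(=O)/C(=C/c1ccc(OCc2ccccc2)c(O)c1)NC(=O)OC(C)(C)C
F2 | step 5 | methyl (Z)-2-(Boc-amino)-3-[4-benzyloxy-3-(4-formylphenoxy)phenyl]acrylate | COC(=O)/C(=C/c1ccc(OCc2ccccc2)c(Oc2ccc(C=O)cc2)c1)NC(=O)OC(C)(C)C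
F3 | step 5 | mixed (Z,Z)-bis(dehydroamino ester), N-Boc on the ring A arm and N-Cbz on the ring B arm | COC(=O)/C(=C/c1ccc(Oc2cc(/C=C(\NC(=O)OC(C)(C)C)C(=O)OC)ccc2OCc2ccccc2)cc1)NC(=O)OCc1ccccc1
F4 | step 5 | mixed (S,S)-bis(amino ester), N-Boc on the ring A arm and N-Cbz on the ring B arm | COC(=O)[C@H](Cc1ccc(Oc2cc(C[C@@H](C(=O)OC)NC(=O)OC(C)(C)C)ccc2OCc2ccccc2)cc1)NC(=O)OCc1ccccc1
F5 | step 5 | mixed (S,S)-bis(α-amino aldehyde), N-Boc on the ring A arm and N-Cbz on the ring B arm | O=C[C@H](Cc1ccc(Oc2cc(C[C@@H](C=O)NC(=O)OC(C)(C)C)ccc2OCc2ccccc2)cc1)NC(=O)OCc1ccccc1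
F6 | step 5 | (S,S)-bis(aldehyde) with free amine on the ring A arm and N-Cbz on the ring B arm | O=C[C@H](Cc1ccc(Oc2cc(C[C@@H](C=O)N)ccc2OCc2ccccc2)cc1)NC(=O)OCc1ccccc1
F7 | step 5 | 14-membered secondary amine with the N4–C3 bond closed, C5 carrying CHO and C2 carrying NHCbz | O=C[C@@H]1Cc2ccc(OCc3ccccc3)c(c2)Oc2ccc(cc2)C[C@H](NC(=O)OCc2ccccc2)CN1
F8 | step 5 | bridged (2S,5S)-tetrahydropyrazine with an N1=C6 imine and free phenol | Oc1ccc2cc1Oc1ccc(cc1)C[C@H]1CN[C@H](C=N1)C2
F9 | step 8 | ring A salicylic acid of the di-Boc macrocycle | O=C(O)c1cc2cc(c1O)Oc1ccc(cc1)C[C@H]1CN(C(=O)OC(C)(C)C)[C@H](CN1C(=O)OC(C)(C)C)C2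
F10 | step 8 | N-(2,6-diamino-4-oxo-3H-pyrimidin-5-yl) amide of F9 | Nc1nc(N)c(NC(=O)c2cc3cc(c2O)Oc2ccc(cc2)C[C@H]2CN(C(=O)OC(C)(C)C)[C@H](CN2C(=O)OC(C)(C)C)C3)c(=O)[nH]1
F11 | step 4 | (S,S)-bis(N-Cbz amino alcohol) of the diaryl ether | OC[C@H](Cc1ccc(Oc2cc(C[C@@H](CO)NC(=O)OCc3ccccc3)ccc2OCc2ccccc2)cc1)NC(=O)OCc1ccccc1
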